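**Retrosynthetic overview**

1. C8–OH is installed last by Mukaiyama (HAT/O2) hydration of the 8(17)-alkene 30. C12–C13 comes from a Ni-catalysed radical cross-electrophile coupling of bromide 21 with the (S)-iodobutenolide 29.
2. Key step: both carbocycles of 21 form in one Ti(III) radical epoxy-polyene bicyclisation of the acyclic, fully oxygenated bromo-epoxide 18 (ring A by C4–C5, then ring B by C9–C10). The C3 epoxide and C6 silyl ether stereocentres direct C4, C5, C9 and C10.
3. 18 is a linear chain grown from 1,5-hexadiyne with CH2O, MeMgBr/Cu (C3=C4), two Zr-catalysed carboaluminations (C5=C10, C8=C9), a Cr-catalysed asymmetric propargylation (C6), oxirane (C11–C12) and Sharpless epoxidation (C3).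
4. 29 comes from pent-3-yn-1-ol (hydrozirconation–iodination, oxidation) and methyl (Z)-3-iodobut-2-enoate by asymmetric Ni/Cr coupling–lactonisation (C16).

Assumption: labdane-type numbering is used throughout (ring carbons C1–C10, side chain C11–C16, C17 = 8-CH3, C18 = 4α-CH2OH, C20 = 10-CH3); the target is 3S,4R,5R,6S,8R,9R,10S,16S.

**Step 1**
Reactants: 1 1,5-hexadiyne; 2 formaldehyde (as paraformaldehyde)
Product: 4 hepta-2,6-diyn-1-ol, via lithium hexa-1,5-diyn-1-ide 3 (not isolated)
Conditions: 1 (3 equiv), n-BuLi (1 equiv), THF, −78 °C; (CH2O)n, −78 °C → rt; H2O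
Reagents that add atoms: none
Why: Acetylide hydroxymethylation, with excess diyne suppressing the bis-adduct; no stereocentre is formed.

**Step 2**
Reactants: 4 hepta-2,6-diyn-1-ol
Product: 6 (2E)-2-methylhept-2-en-6-yn-1-ol, via alkenylmagnesium chelate 5 (not isolated)
Conditions: MeMgBr (4 equiv), CuI (15 mol%), THF, −20 °C → rt; aq NH4Cl
Reagents that add atoms: methylmagnesium bromide, C[Mg]Br
Why: Duboudin–Jousseaume Cu-catalysed, alkoxide-directed anti-carbomagnesiation of the 2-alkyn-1-ol puts CH3 on C4 and Mg on C3 cis to CH2O (five-membered chelate), so protonation gives the E-alkene (CH2OH trans to the chain), while the terminal alkyne sits as its inert magnesium acetylide.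

**Step 3**
Reactants: 6 (2E)-2-methylhept-2-en-6-yn-1-ol
Product: 7 triethyl{[(2E)-2-methylhept-2-en-6-yn-1-yl]oxy}silane
Conditions: TESCl, imidazole, CH2Cl2, 0 °C
Reagents that add atoms: chlorotriethylsilane, CC[Si](Cl)(CC)CC
Why: Standard silylation; the C18 oxygen must be masked for the allylic oxidation in step 5.

**Step 4**
Reactants: 7 the TES ether; 2 formaldehyde (as paraformaldehyde)
Product: 9 (2E,6E)-3,7-dimethyl-8-(triethylsilyloxy)octa-2,6-dien-1-ol, via alkenyldimethylalane 8 (not isolated)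
Conditions: Me3Al (2 equiv), Cp2ZrCl2 (0.25 equiv), CH2Cl2, 0 °C → rt; evaporate; n-BuLi, THF/hexane, −30 °C; (CH2O)n, rt
Reagents that add atoms: trimethylaluminium, C[Al](C)C
Why: Negishi Zr-catalysed carboalumination adds CH3 (to C10) and Al (to C5) syn across the terminal alkyne, and the derived alanate is hydroxymethylated with retention, giving the E-trisubstituted C5=C10 alkene.

**Step 5**
Reactants: 9 the allylic alcohol
Product: 10 (2E,6E)-3,7-dimethyl-8-(triethylsilyloxy)octa-2,6-dienal
Conditions: MnO2, CH2Cl2, rt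
Reagents that add atoms: none
Why: Chemoselective allylic oxidation without E/Z isomerisation.

**Step 6**
Reactants: 10 the enal; 11 propargyl bromide
Product: 12 (4S,5E,9E)-6,10-dimethyl-4,11-bis(triethylsilyloxy)undeca-5,9-dien-1-yne
Conditions: CrCl2 (10 mol%), chiral carbazole-bis(oxazoline) ligand (Nakada type, enantiomer giving Si-face attack, 10 mol%), Mn powder, TESCl, THF, rt
Reagents that add atoms: chlorotriethylsilane, CC[Si](Cl)(CC)CC
Why: Catalytic asymmetric Nozaki–Hiyama propargylation, in which the allenylchromium(III) formed by SET adds SE2′ in a 1,2-fashion to the enal under ligand control to set C6 (S); TESCl replaces TMSCl as turnover reagent, so the carbinol is released directly as its TES ether.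

**Step 7**
Reactants: 12 the enyne; 13 oxirane
Product: 15 (3E,6S,7E,11E)-4,8,12-trimethyl-6,13-bis(triethylsilyloxy)trideca-3,7,11-trien-1-ol, via alkenyldimethylalane 14 (not isolated)
Conditions: Me3Al (2.5 equiv), Cp2ZrCl2 (0.3 equiv), CH2Cl2, rt; evaporate; n-BuLi, THF/hexane, −30 °C; oxirane, −30 °C → rt
Reagents that add atoms: trimethylaluminium, C[Al](C)C
Why: A second Negishi carboalumination sets the E-C8=C9 alkene (CH3 on C8), and the alanate opens oxirane to add C11–C12 with a primary OH.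

**Step 8**
Reactants: 15 the primary alcohol
Product: 17 (2E,6E,8S,10E)-13-bromo-2,6,10-trimethyl-8-(triethylsilyloxy)trideca-2,6,10-trien-1-ol, via bis-TES bromide 16 (not isolated)
Conditions: CBr4, PPh3, 2,6-lutidine, CH2Cl2, −20 → 0 °C; then MeOH, PPTS (0.2 equiv), 0 °C
Reagents that add atoms: carbon tetrabromide, BrC(Br)(Br)Br
Why: Appel bromination of the only free (primary) alcohol, followed in the same flask by acid methanolysis, which removes the unhindered primary allylic TES ether much faster than the hindered secondary C6 TES ether.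

**Step 9**
Reactants: 17 the allylic alcohol
Product: 18 [(2S,3S)-3-[(3E,5S,7E)-10-bromo-3,7-dimethyl-5-(triethylsilyloxy)deca-3,7-dien-1-yl]-2-methyloxiran-2-yl]methanol
Conditions: Ti(OiPr)4 (10 mol%), L-(+)-DIPT (12 mol%), t-BuOOH, 4 Å MS, CH2Cl2, −25 °C
Reagents that add atoms: tert-butyl hydroperoxide, CC(C)(C)OO
Why: Sharpless asymmetric epoxidation touches only the alkene of the free allylic alcohol; L-(+)-tartrate gives the (2S,3S)-epoxide (same sense as (E)-2-hexenol and geraniol), which fixes C3 as S.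

**Step 10 (key step)**
Reactants: 18 the epoxy alcohol
Product: 21 12-bromo-13,14,15,16-tetranorlabd-8(17)-ene-3β,6α,18-triol (trans-decalin; 4α-CH2OH, 4β-CH3, 5α-H, 9α-H, 10β-CH3), via C-18 TMS ether 19 (not isolated), via trisilyl bicycle 20 (not isolated)
Conditions: TMSCl (5 equiv), 2,4,6-collidine (8 equiv), THF, rt, 30 min; Cp2TiCl2 (0.3 equiv), Mn dust (8 equiv), THF (0.02 M), rt, 12 h; filter; CSA (0.3 equiv), MeOH, 0 °C → rt
Reagents that add atoms: none
Why: Ti(III)-mediated radical epoxy-polyene bicyclisation (RajanBabu–Nugent opening under Cuerva–Justicia catalytic conditions): the tertiary C4 radical closes 6-endo onto C5 and the C10 radical 6-endo onto C9 through a chair–chair fold with C3–OTi, C6–OSi and the larger CH2OSi group on C4 all equatorial, then Ti-mediated β-H loss gives the 8(17)-alkene, so C4, C5, C9 and C10 are set in one operation under matched control by C3 and C6.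

**Step 11**
Reactants: 22 pent-3-yn-1-ol
Product: 24 (3E)-4-iodopent-3-en-1-ol, via alkenylzirconocene 23 (not isolated)
Conditions: Cp2Zr(H)Cl (2.5 equiv), THF, rt → 45 °C; I2, 0 °C
Reagents that add atoms: iodine, II
Why: Schwartz syn-hydrozirconation with excess reagent equilibrates Zr to the less hindered methyl-bearing carbon; iodinolysis with retention gives the E-2-iodo-2-alkene (I trans to the chain).

**Step 12**
Reactants: 24 the iodo alcohol
Product: 25 (3E)-4-iodopent-3-enal
Conditions: Dess–Martin periodinane, CH2Cl2, 0 °C; used at once without chromatography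
Reagents that add atoms: none
Why: Neutral Dess–Martin oxidation avoids conjugation of the β,γ-unsaturated aldehyde.

**Step 13**
Reactants: 26 methyl but-2-ynoate
Product: 27 methyl (2Z)-3-iodobut-2-enoate
Conditions: NaI, AcOH, 115 °C
Reagents that add atoms: sodium iodide, [Na+].[I-]
Why: Stereoselective anti-hydroiodination of the ynoate gives the Z-β-iodo enoate (I cis to CO2Me).

**Step 14**
Reactants: 25 the aldehyde; 27 the iodo enoate
Product: 29 (5S)-5-[(2E)-3-iodobut-2-en-1-yl]-4-methylfuran-2(5H)-one, via hydroxy ester 28 (not isolated)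
Conditions: CrCl2 (3 equiv), NiCl2 (2 mol%), chiral sulfonamide–oxazoline ligand (Kishi type, enantiomer giving 16S), Et3N, THF/MeCN, rt; then PPTS (cat.), CH2Cl2
Reagents that add atoms: none
Why: Asymmetric Nozaki–Hiyama–Kishi coupling, in which Ni(0) activates the electron-poor β-iodo enoate far faster than the unactivated 2-iodoalkene of 25 and the alkenylchromium adds with retention of the Z geometry and ligand control of C16 (S), so the γ-hydroxy Z-enoate lactonises to the butenolide.

**Step 15**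
Reactants: 21 the bromo triol; 29 the iodobutenolide
Product: 30 (5S)-4-methyl-5-[(2E)-3-methyl-5-(3β,6α,18-trihydroxy-14,15,16-trinorlabd-8(17)-en-13-yl)... i.e. the 8-deoxy-8(17)-ene of the target (C12–C13 joined, E-C13=C14)
Conditions: NiBr2·glyme (10 mol%), 4,4′-di-tert-butyl-2,2′-bipyridine (10 mol%), Zn dust (2.5 equiv), DMA, rt
Reagents that add atoms: none
Why: Ni-catalysed reductive cross-electrophile coupling (Weix type), in which Ni(0) inserts into the vinyl iodide with retention, the primary C12 radical formed from the bromide is captured by alkenyl–Ni(II), and reductive elimination forms C12–C13 with the E geometry intact under base-free conditions that leave C16 and the free hydroxyls untouched.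

**Step 16**
Reactants: 30 the 8(17)-alkene
Product: 32 target CNP0307004.1, via C-8 hydroperoxide 31 (not isolated)
Conditions: Co(acac)2 (0.2 equiv), PhSiH3 (2 equiv), O2 (1 atm), i-PrOH/THF, 0 °C → rt; then PPh3
Reagents that add atoms: dioxygen, O=O
Why: Mukaiyama hydration, in which Co–H HAT to the terminal CH2 gives the tertiary C8 radical that is trapped by O2; the 1,1-disubstituted alkene reacts ahead of the trisubstituted C13=C14 alkene and the butenolide (limonene → α-terpineol and carvone precedents), and O2 adds on the α face anti to the axial C10 methyl to give the equatorial 8α-OH with axial 8β-CH3.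

**Compound list**

1 | 1,5-hexadiyne | C#CCCC#C | starting material
2 | formaldehyde (as paraformaldehyde) | C=O | starting material
3 | lithium hexa-1,5-diyn-1-ide | [Li]C#CCCC#C | intermediate
4 | hepta-2,6-diyn-1-ol | OCC#CCCC#C | intermediate
5 | alkenylmagnesium chelate (Mg on C3 cis to CH2OMgBr; magnesium acetylide) | C/C(CO[Mg]Br)=C(/[Mg]Br)CCC#C[Mg]Br | intermediate
6 | (2E)-2-methylhept-2-en-6-yn-1-ol | OC/C(C)=C/CCC#C | intermediate
7 | triethyl{[(2E)-2-methylhept-2-en-6-yn-1-yl]oxy}silane | CC[Si](CC)(CC)OC/C(C)=C/CCC#C | intermediate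
8 | dimethyl[(1E,5E)-2,6-dimethyl-7-(triethylsilyloxy)hepta-1,5-dien-1-yl]alane | CC[Si](CC)(CC)OC/C(C)=C/CC/C(C)=C/[Al](C)C | intermediate
9 | (2E,6E)-3,7-dimethyl-8-(triethylsilyloxy)octa-2,6-dien-1-ol | CC[Si](CC)(CC)OC/C(C)=C/CC/C(C)=C/CO | intermediate
10 | (2E,6E)-3,7-dimethyl-8-(triethylsilyloxy)octa-2,6-dienal | CC[Si](CC)(CC)OC/C(C)=C/CC/C(C)=C/C=O | intermediate
11 | propargyl bromide | C#CCBr | starting material
12 | (4S,5E,9E)-6,10-dimethyl-4,11-bis(triethylsilyloxy)undeca-5,9-dien-1-yne | CC[Si](CC)(CC)OC/C(C)=C/CC/C(C)=C/[C@@H](O[Si](CC)(CC)CC)CC#C | intermediate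
13 | oxirane | C1CO1 | starting material
14 | dimethyl[(1E,4S,5E,9E)-2,6,10-trimethyl-4,11-bis(triethylsilyloxy)undeca-1,5,9-trien-1-yl]alane | CC[Si](CC)(CC)OC/C(C)=C/CC/C(C)=C/[C@@H](O[Si](CC)(CC)CC)C/C(C)=C/[Al](C)C | intermediate
15 | (3E,6S,7E,11E)-4,8,12-trimethyl-6,13-bis(triethylsilyloxy)trideca-3,7,11-trien-1-ol | CC[Si](CC)(CC)OC/C(C)=C/CC/C(C)=C/[C@@H](O[Si](CC)(CC)CC)C/C(C)=C/CCO | intermediate
16 | (2E,6E,8S,10E)-13-bromo-2,6,10-trimethyl-1,8-bis(triethylsilyloxy)trideca-2,6,10-triene | CC[Si](CC)(CC)OC/C(C)=C/CC/C(C)=C/[C@@H](O[Si](CC)(CC)CC)C/C(C)=C/CCBr | intermediate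
17 | (2E,6E,8S,10E)-13-bromo-2,6,10-trimethyl-8-(triethylsilyloxy)trideca-2,6,10-trien-1-ol | OC/C(C)=C/CC/C(C)=C/[C@@H](O[Si](CC)(CC)CC)C/C(C)=C/CCBr | intermediate
18 | [(2S,3S)-3-[(3E,5S,7E)-10-bromo-3,7-dimethyl-5-(triethylsilyloxy)deca-3,7-dien-1-yl]-2-methyloxiran-2-yl]methanol | OC[C@]1(C)O[C@H]1CC/C(C)=C/[C@@H](O[Si](CC)(CC)CC)C/C(C)=C/CCBr | intermediate
19 | C-18 trimethylsilyl ether of 18 | C[Si](C)(C)OC[C@]1(C)O[C@H]1CC/C(C)=C/[C@@H](O[Si](CC)(CC)CC)C/C(C)=C/CCBr | intermediate
20 | 3,18-bis(trimethylsilyl) 6-triethylsilyl ether of 21 | BrCC[C@@H]1[C@@]2(C)CC[C@H](O[Si](C)(C)C)[C@@](C)(CO[Si](C)(C)C)[C@@H]2[C@@H](O[Si](CC)(CC)CC)CC1=C | intermediate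
21 | 12-bromo-13,14,15,16-tetranorlabd-8(17)-ene-3β,6α,18-triol | BrCC[C@@H]1[C@@]2(C)CC[C@H](O)[C@@](C)(CO)[C@@H]2[C@@H](O)CC1=C | intermediate
22 | pent-3-yn-1-ol | CC#CCCO | starting material
23 | (E)-alkenylzirconocene chloride of the zirconium alkoxide (Cp drawn σ-bonded) | C/C(=C\CCO[Zr](Cl)(C1C=CC=C1)C1C=CC=C1)[Zr](Cl)(C1C=CC=C1)C1C=CC=C1 | intermediate
24 | (3E)-4-iodopent-3-en-1-ol | C/C(I)=C\CCO | intermediate
25 | (3E)-4-iodopent-3-enal | C/C(I)=C\CC=O | intermediate
26 | methyl but-2-ynoate | CC#CC(=O)OC | starting material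
27 | methyl (2Z)-3-iodobut-2-enoate | C/C(I)=C/C(=O)OC | intermediate
28 | methyl (2Z,4S,6E)-4-hydroxy-7-iodo-3-methylocta-2,6-dienoate | COC(=O)/C=C(/C)[C@@H](O)C/C=C(\C)I | intermediate
29 | (5S)-5-[(2E)-3-iodobut-2-en-1-yl]-4-methylfuran-2(5H)-one | CC1=CC(=O)O[C@H]1C/C=C(\C)I | intermediate
30 | 8-deoxy-8(17)-ene of the target (3β,6α,18-triol, 13E, 16S butenolide) | CC1=CC(=O)O[C@H]1C/C=C(\C)CC[C@@H]1[C@@]2(C)CC[C@H](O)[C@@](C)(CO)[C@@H]2[C@@H](O)CC1=C | intermediate
31 | 8α-hydroperoxide of the target skeleton | CC1=CC(=O)O[C@H]1C/C=C(\C)CC[C@@H]1[C@@]2(C)CC[C@H](O)[C@@](C)(CO)[C@@H]2[C@@H](O)C[C@@]1(C)OO | intermediate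
32 | CNP0307004.1 (3β,6α,8α,18-tetrahydroxy, 13E, 16S butenolide) | CC1=CC(=O)O[C@H]1C/C=C(\C)CC[C@@H]1[C@@]2(C)CC[C@H](O)[C@@](C)(CO)[C@@H]2[C@@H](O)C[C@@]1(C)O | target

**Step count and risk**

Total steps: 16. Longest linear sequence: 12 (steps 1–10, 15, 16).

Step 10 (radical bicyclisation). The C6 silyloxy group crowds C4–C5 bond formation and lies peri to the equatorial C4 substituent, so the cascade may stop at the monocycle or give the C4 epimer. Fallback: from 18, silylate (TESCl, imidazole) to the C-18 triethylsilyl ether F1 and run a Lewis-acid cationic epoxy-polyene cyclisation (MeAlCl2, CH2Cl2, −94 °C). Anti opening of the epoxide then delivers the E-CH2OSi group stereospecifically to the 4α position, and proton loss gives the bicyclic 6,18-bis-TES ether F2, in which any Δ7 isomer converges at the later HAT hydration. CSA/MeOH returns to the route at 21.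

Step 15 (late-stage reductive coupling). Hydrodehalogenation of 21 or homodimerisation of the hindered vinyl iodide may dominate. Fallback: from 21, persilylate (TESOTf, 2,6-lutidine) to the tris-TES ether F3, insert zinc (Zn dust, cat. I2, DMA, 70 °C) to give the alkylzinc bromide F4, and couple with 29 in a Pd-catalysed Negishi reaction (Pd(dppf)Cl2, THF/DMA, rt) to the tris-TES ether of the coupled product F5. CSA/MeOH returns to the route at 30.

Step 16 (final hydration). The α:β ratio at C8 and the selectivity against the C13=C14 alkene may be modest. Fallback: from 30, oxymercuration with Hg(OAc)2 (1.05 equiv, THF/H2O, 0 °C) selects the 1,1-disubstituted alkene and delivers water to C8 along the equatorial α trajectory (the axial path is blocked by the C10 methyl), giving the 17-(acetoxymercurio)-8α-ol F6. Alkaline NaBH4 demercuration returns to the route at 32.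

Further compounds
F1 | step 10 | C-18 triethylsilyl ether of 18 | CC[Si](CC)(CC)OC[C@]1(C)O[C@H]1CC/C(C)=C/[C@@H](O[Si](CC)(CC)CC)C/C(C)=C/CCBr
F2 | step 10 | 6,18-bis(triethylsilyl) ether of 21 | BrCC[C@@H]1[C@@]2(C)CC[C@H](O)[C@@](C)(CO[Si](CC)(CC)CC)[C@@H]2[C@@H](O[Si](CC)(CC)CC)CC1=C
F3 | step 15 | 3,6,18-tris(triethylsilyl) ether of 21 | BrCC[C@@H]1[C@@]2(C)CC[C@H](O[Si](CC)(CC)CC)[C@@](C)(CO[Si](CC)(CC)CC)[C@@H]2[C@@H](O[Si](CC)(CC)CC)CC1=C
F4 | step 15 | alkylzinc bromide from F3 | Br[Zn]CC[C@@H]1[C@@]2(C)CC[C@H](O[Si](CC)(CC)CC)[C@@](C)(CO[Si](CC)(CC)CC)[C@@H]2[C@@H](O[Si](CC)(CC)CC)CC1=C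
F5 | step 15 | 3,6,18-tris(triethylsilyl) ether of 30 | CC1=CC(=O)O[C@H]1C/C=C(\C)CC[C@@H]1[C@@]2(C)CC[C@H](O[Si](CC)(CC)CC)[C@@](C)(CO[Si](CC)(CC)CC)[C@@H]2[C@@H](O[Si](CC)(CC)CC)CC1=C
F6 | step 16 | 17-(acetoxymercurio) derivative of 32 | CC1=CC(=O)O[C@H]1C/C=C(\C)CC[C@@H]1[C@@]2(C)CC[C@H](O)[C@@](C)(CO)[C@@H]2[C@@H](O)C[C@@]1(C[Hg]OC(C)=O)O
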